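**Plan**

1. Numbering used here: tetralin C-1 (side chain), C-4 (methyl), C-4a/C-8a (ring fusion), C-5 and C-6 (OH), C-7 (CO2H); side chain C-11 (bearing the C-20 hydroxymethyl) to C-16. Retrosynthetic cuts, in order: (a) C-7–CO2H; (b) aryl C-4a–C-4 of ring B; (c) C-3–C-4; (d) C-1–C-11.
2. Forward: side-chain aldehyde 4 and aryl vinyl carbinol 6 are joined at C-1–C-11 with the arene present from the start. The vinyl group becomes a primary, then a secondary boronic ester. Ring B is closed by contraction of a seven-membered cyclic aryl(alkyl)boronate complex with excision of boron. Carboxylation at C-7 and ether cleavage finish the route.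
3. Enabling feature: the arene is 1,2-dioxygenated, with the C-6 oxygen meta to C-4a and ortho to a free C-7–H. An electrophile therefore enters at C-7, para to a boron held on C-4a, and makes C-4a the terminus of a 1,2-shift. C-4 is a secondary methyl-bearing carbon that can be carried as a configurationally stable secondary boronic ester.
4. Stereochemistry: C-15 from (R)-3-bromo-2-methylpropan-1-ol; C-1 and C-11 together by dual iridium/amine catalysis (catalyst control); C-4 by (−)-sparteine-controlled lithiation–borylation, then transferred with retention in the 1,2-shift, which fixes the 1,4-trans relation without 1,4-induction.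

Key step: step 9

Assumption: in step 5 the (R)-configured phosphoramidite–olefin ligand on iridium is taken to give the (3S) benzylic centre; if the sense of induction is the opposite one, the (S)-ligand is used, since the amine catalyst fixes C-2 independently.

**Route**

Step 1
Reactants: 1 (R)-3-bromo-2-methylpropan-1-ol
Product: 2 (R)-(3-bromo-2-methylpropoxy)(tert-butyl)dimethylsilane
Conditions: TBSCl, imidazole, CH2Cl2, 0 °C to rt
Reagents that add atoms: tert-butyldimethylsilyl chloride, CC(C)(C)[Si](C)(C)Cl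
Why: Imidazole-promoted silylation of a primary alcohol (silyl ether formation) leaves the stereocentre untouched.

Step 2
Reactants: 2 (R)-(3-bromo-2-methylpropoxy)(tert-butyl)dimethylsilane
Product: 3 tert-butyldimethyl{[(2S)-2-methylhex-5-en-1-yl]oxy}silane
Conditions: allylmagnesium bromide, CuI (10 mol%), THF, 0 °C to rt
Reagents that add atoms: allylmagnesium bromide, C=CC[Mg]Br
Why: Copper-catalysed sp3–sp3 cross-coupling of a primary alkyl bromide with an allyl Grignard reagent forms C-13–C-14 without involving the β-stereocentre.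

Step 3
Reactants: 3 tert-butyldimethyl{[(2S)-2-methylhex-5-en-1-yl]oxy}silane
Product: 4 (6S)-7-(tert-butyldimethylsilyloxy)-6-methylheptanal
Conditions: Rh(acac)(CO)2 (1 mol%), BiPhePhos (3 mol%), CO/H2 (1:1, 10 bar), toluene, 60 °C
Reagents that add atoms: carbon monoxide, [C-]#[O+]
Why: Rhodium-catalysed hydroformylation with the wide-bite-angle bisphosphite BiPhePhos is selective for the linear aldehyde of a terminal alkene and tolerates the silyl ether.

Step 4
Reactants: 5 2-bromo-3,4-dimethoxybenzaldehyde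
Product: 6 rac-1-(2-bromo-3,4-dimethoxyphenyl)prop-2-en-1-ol
Conditions: vinylmagnesium bromide, THF, −78 to 0 °C; then H2O
Reagents that add atoms: vinylmagnesium bromide, C=C[Mg]Br
Why: Grignard 1,2-addition to an aromatic aldehyde gives the racemic branched allylic alcohol that the next step needs, the aryl bromide being inert to the Grignard reagent at low temperature.

Step 5
Reactants: 4 (6S)-7-(tert-butyldimethylsilyloxy)-6-methylheptanal; 6 rac-1-(2-bromo-3,4-dimethoxyphenyl)prop-2-en-1-ol (1.5 equiv)
Product: 8 (2S,3S)-3-(2-bromo-3,4-dimethoxyphenyl)-2-[(4S)-5-(tert-butyldimethylsilyloxy)-4-methylpentyl]pent-4-en-1-ol, via pentenal 7 (not isolated)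
Conditions: [Ir(cod)Cl]2 (3 mol%), (R)-4-(5H-dibenzo[b,f]azepin-5-yl)dinaphtho[2,1-d:1',2'-f][1,3,2]dioxaphosphepine (12 mol%), (R)-2-{bis[3,5-bis(trifluoromethyl)phenyl][(trimethylsilyl)oxy]methyl}pyrrolidine (15 mol%), (MeO)2P(O)OH (50 mol%), 1,2-dichloroethane, 25 °C; then NaBH4, MeOH, 0 °C
Reagents that add atoms: none
Why: Dual iridium/amine catalysis (iridium-catalysed allylic substitution joined to enamine catalysis): both enantiomers of 6 ionise to the same aryl-substituted allyl–iridium electrophile, which is attacked at its branched terminus by the enamine of 4, the ligand on iridium fixing the benzylic centre (3S) and the prolinol ether, by shielding one enamine face, fixing the α-centre (2S) independently, after which borohydride reduction in the same flask protects the α-centre from epimerisation.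

Step 6
Reactants: 8 (2S,3S)-3-(2-bromo-3,4-dimethoxyphenyl)-2-[(4S)-5-(tert-butyldimethylsilyloxy)-4-methylpentyl]pent-4-en-1-ol
Product: 9 (3S,4S,8S)-3-(2-bromo-3,4-dimethoxyphenyl)-9-(tert-butyldimethylsilyloxy)-4-[(tert-butyldimethylsilyloxy)methyl]-8-methylnon-1-ene
Conditions: TBSCl, imidazole, DMF, rt
Reagents that add atoms: tert-butyldimethylsilyl chloride, CC(C)(C)[Si](C)(C)Cl
Why: Silylation of the primary alcohol (silyl ether formation) gives both side-chain oxygens the same protecting group, which is stable to the organolithium steps that follow.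

Step 7
Reactants: 9 (3S,4S,8S)-3-(2-bromo-3,4-dimethoxyphenyl)-9-(tert-butyldimethylsilyloxy)-4-[(tert-butyldimethylsilyloxy)methyl]-8-methylnon-1-ene
Product: 10 2-[(3S,4S,8S)-3-(2-bromo-3,4-dimethoxyphenyl)-9-(tert-butyldimethylsilyloxy)-4-[(tert-butyldimethylsilyloxy)methyl]-8-methylnonyl]-4,4,5,5-tetramethyl-1,3,2-dioxaborolane
Conditions: pinacolborane, [Ir(cod)Cl]2 (1.5 mol%), dppm (3 mol%), CH2Cl2, rt
Reagents that add atoms: pinacolborane, [H]B1OC(C)(C)C(C)(C)O1
Why: Iridium-catalysed hydroboration of a terminal alkene with pinacolborane places boron on the terminal carbon (C-3), forms no stereocentre and leaves the aryl bromide untouched at room temperature.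

Step 8
Reactants: 10 2-[(3S,4S,8S)-3-(2-bromo-3,4-dimethoxyphenyl)-9-(tert-butyldimethylsilyloxy)-4-[(tert-butyldimethylsilyloxy)methyl]-8-methylnonyl]-4,4,5,5-tetramethyl-1,3,2-dioxaborolane
Product: 12 2-[(2R,5S,6S,10S)-5-(2-bromo-3,4-dimethoxyphenyl)-11-(tert-butyldimethylsilyloxy)-6-[(tert-butyldimethylsilyloxy)methyl]-10-methylundecan-2-yl]-4,4,5,5-tetramethyl-1,3,2-dioxaborolane, via boronate complex 11 (not isolated)
Conditions: ethyl 2,4,6-triisopropylbenzoate (1.3 equiv), (−)-sparteine (1.3 equiv), s-BuLi (1.2 equiv), Et2O, −78 °C; then 10, −78 °C; then 35 °C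
Reagents that add atoms: ethyl 2,4,6-triisopropylbenzoate, CCOC(=O)c1c(C(C)C)cc(C(C)C)cc1C(C)C
Why: Lithiation–borylation (a reagent-controlled Matteson-type homologation): (−)-sparteine-mediated removal of the pro-S proton gives the (S)-lithiated benzoate, which adds to boron with retention, and the primary alkyl group then migrates with inversion and loss of the benzoate to give the (R)-secondary boronate, no free s-BuLi being left to attack the aryl bromide.

Step 9
Reactants: 12 2-[(2R,5S,6S,10S)-5-(2-bromo-3,4-dimethoxyphenyl)-11-(tert-butyldimethylsilyloxy)-6-[(tert-butyldimethylsilyloxy)methyl]-10-methylundecan-2-yl]-4,4,5,5-tetramethyl-1,3,2-dioxaborolane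
Product: 16 (1S,4R)-1-[(2S,6S)-1,7-bis(tert-butyldimethylsilyloxy)-6-methylheptan-2-yl]-5,6-dimethoxy-4-methyl-1,2,3,4-tetrahydronaphthalene, via aryllithium 13 (not isolated), via cyclic boronate complex 14 (not isolated), via bromodihydronaphthalene boronate 15 (not isolated)
Conditions: t-BuLi (2.05 equiv), THF, −100 to −78 °C; then NBS, THF, −78 °C to rt
Reagents that add atoms: none
Why: Proposed new method: bromine–lithium exchange, expected to outrun addition of the bulky t-BuLi to the hindered secondary boronate at −100 °C (as in a Parham cyclisation), gives aryllithium 13, which the tethered boron captures as the seven-membered cyclic boronate complex 14; NBS then brominates the arene of 14 at C-7, the cyclohexadienyl cation triggers a 1,2-shift of the secondary alkyl carbon C-4 from boron to C-4a, and loss of bromide and of the boryl group from 15 restores the aromatic ring. The closest known reaction type is the intermolecular, electrophile-induced 1,2-metallate coupling of electron-rich aryllithiums with secondary pinacol boronic esters, which is stereospecific; here it is run inside a ring, so that boron is excised from a benzo-fused borepane and the tetralin results. Ring B is closed by ring contraction of the seven-membered boracycle to the six-membered carbocycle through a 1,2-migration, not by a direct cyclisation onto a cation, radical or metal. The new benzylic stereocentre C-4 is controlled by the migrating carbon itself, which keeps its configuration (retention), so the (R)-boronate gives the (4R)-methyl centre trans to the C-1 side chain. The step needs bromination at C-7 in preference to ipso attack at the boron-bearing C-4a or attack at C-8; the C-6 methoxy group (ortho to C-7, meta to boron) and the electron-releasing C–B bond of the boronate (para to C-7) both direct there, while the C-5 methoxy group is twisted out of conjugation by its two ortho neighbours.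

Step 10
Reactants: 16 (1S,4R)-1-[(2S,6S)-1,7-bis(tert-butyldimethylsilyloxy)-6-methylheptan-2-yl]-5,6-dimethoxy-4-methyl-1,2,3,4-tetrahydronaphthalene
Product: 18 (5R,8S)-8-[(2S,6S)-1,7-bis(tert-butyldimethylsilyloxy)-6-methylheptan-2-yl]-3,4-dimethoxy-5-methyl-5,6,7,8-tetrahydronaphthalene-2-carboxylic acid, via aryllithium 17 (not isolated)
Conditions: n-BuLi, TMEDA, Et2O, 0 °C to rt; then CO2, −78 °C to rt; then dilute aq. HCl, 0 °C
Reagents that add atoms: carbon dioxide, O=C=O
Why: Directed ortho-metalation followed by carboxylation: the C-6 methoxy group is the only director with a free ortho position, so lithiation gives 17 at C-7 and CO2 converts it into the benzoic acid.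

Step 11
Reactants: 18 (5R,8S)-8-[(2S,6S)-1,7-bis(tert-butyldimethylsilyloxy)-6-methylheptan-2-yl]-3,4-dimethoxy-5-methyl-5,6,7,8-tetrahydronaphthalene-2-carboxylic acid
Product: 19 (5R,8S)-8-[(2S,6S)-1,7-dihydroxy-6-methylheptan-2-yl]-3,4-dihydroxy-5-methyl-5,6,7,8-tetrahydronaphthalene-2-carboxylic acid (CNP0255074.1)
Conditions: BBr3, CH2Cl2, −78 to 0 °C; then H2O/THF, rt
Reagents that add atoms: none
Why: Lewis-acid ether cleavage with BBr3 removes both aryl methyl ethers (the one next to the carboxyl group with chelation assistance) and both silyl ethers, and hydrolysis of the borates then frees the catechol, the diol and the acid without touching a stereocentre.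

**Compound list**

1 | (R)-3-bromo-2-methylpropan-1-ol | C[C@H](CO)CBr | starting material
2 | (R)-(3-bromo-2-methylpropoxy)(tert-butyl)dimethylsilane | C[C@H](CO[Si](C)(C)C(C)(C)C)CBr | intermediate
3 | tert-butyldimethyl{[(2S)-2-methylhex-5-en-1-yl]oxy}silane | C[C@H](CO[Si](C)(C)C(C)(C)C)CCC=C | intermediate
4 | (6S)-7-(tert-butyldimethylsilyloxy)-6-methylheptanal | C[C@H](CO[Si](C)(C)C(C)(C)C)CCCCC=O | intermediate
5 | 2-bromo-3,4-dimethoxybenzaldehyde | COc1ccc(C=O)c(Br)c1OC | starting material
6 | rac-1-(2-bromo-3,4-dimethoxyphenyl)prop-2-en-1-ol | C=CC(O)c1ccc(OC)c(OC)c1Br | intermediate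
7 | (2S,3S)-3-(2-bromo-3,4-dimethoxyphenyl)-2-[(4S)-5-(tert-butyldimethylsilyloxy)-4-methylpentyl]pent-4-enal (not isolated) | C[C@H](CO[Si](C)(C)C(C)(C)C)CCC[C@H](C=O)[C@H](C=C)c1ccc(OC)c(OC)c1Br | intermediate
8 | (2S,3S)-3-(2-bromo-3,4-dimethoxyphenyl)-2-[(4S)-5-(tert-butyldimethylsilyloxy)-4-methylpentyl]pent-4-en-1-ol | C[C@H](CO[Si](C)(C)C(C)(C)C)CCC[C@H](CO)[C@H](C=C)c1ccc(OC)c(OC)c1Br | intermediate
9 | (3S,4S,8S)-3-(2-bromo-3,4-dimethoxyphenyl)-9-(tert-butyldimethylsilyloxy)-4-[(tert-butyldimethylsilyloxy)methyl]-8-methylnon-1-ene | C[C@H](CO[Si](C)(C)C(C)(C)C)CCC[C@H](CO[Si](C)(C)C(C)(C)C)[C@H](C=C)c1ccc(OC)c(OC)c1Br | intermediate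
10 | 2-[(3S,4S,8S)-3-(2-bromo-3,4-dimethoxyphenyl)-9-(tert-butyldimethylsilyloxy)-4-[(tert-butyldimethylsilyloxy)methyl]-8-methylnonyl]-4,4,5,5-tetramethyl-1,3,2-dioxaborolane | C[C@H](CO[Si](C)(C)C(C)(C)C)CCC[C@H](CO[Si](C)(C)C(C)(C)C)[C@H](CCB1OC(C)(C)C(C)(C)O1)c1ccc(OC)c(OC)c1Br | intermediate
11 | lithium boronate complex of 10, the boron made tetracoordinate by an (S)-1-(2,4,6-triisopropylbenzoyloxy)ethyl group (not isolated) | C[C@H](CO[Si](C)(C)C(C)(C)C)CCC[C@H](CO[Si](C)(C)C(C)(C)C)[C@H](CC[B-]1([C@@H](C)OC(=O)c2c(C(C)C)cc(C(C)C)cc2C(C)C)OC(C)(C)C(C)(C)O1)c1ccc(OC)c(OC)c1Br.[Li+] | intermediate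
12 | 2-[(2R,5S,6S,10S)-5-(2-bromo-3,4-dimethoxyphenyl)-11-(tert-butyldimethylsilyloxy)-6-[(tert-butyldimethylsilyloxy)methyl]-10-methylundecan-2-yl]-4,4,5,5-tetramethyl-1,3,2-dioxaborolane | C[C@H](CO[Si](C)(C)C(C)(C)C)CCC[C@H](CO[Si](C)(C)C(C)(C)C)[C@H](CC[C@@H](C)B1OC(C)(C)C(C)(C)O1)c1ccc(OC)c(OC)c1Br | intermediate
13 | aryllithium of 12, lithium in place of bromine (not isolated) | C[C@H](CO[Si](C)(C)C(C)(C)C)CCC[C@H](CO[Si](C)(C)C(C)(C)C)[C@H](CC[C@@H](C)B1OC(C)(C)C(C)(C)O1)c1ccc(OC)c(OC)c1[Li] | intermediate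
14 | lithium salt of the seven-membered cyclic boronate complex, tetracoordinate pinacolato-boron bonded to aryl C-4a and to C-4 (not isolated) | C[C@H](CO[Si](C)(C)C(C)(C)C)CCC[C@H](CO[Si](C)(C)C(C)(C)C)[C@@H]1CC[C@@H](C)[B-]2(OC(C)(C)C(C)(C)O2)c2c1ccc(OC)c2OC.[Li+] | intermediate
15 | 7-bromo-4a-(pinacolatoboryl)-4a,7-dihydro analogue of 16, configuration at C-4a and C-7 not defined (not isolated) | C[C@H](CO[Si](C)(C)C(C)(C)C)CCC[C@H](CO[Si](C)(C)C(C)(C)C)[C@@H]1CC[C@@H](C)C2(B3OC(C)(C)C(C)(C)O3)C1=CC(Br)C(OC)=C2OC | intermediate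
16 | (1S,4R)-1-[(2S,6S)-1,7-bis(tert-butyldimethylsilyloxy)-6-methylheptan-2-yl]-5,6-dimethoxy-4-methyl-1,2,3,4-tetrahydronaphthalene | C[C@H](CO[Si](C)(C)C(C)(C)C)CCC[C@H](CO[Si](C)(C)C(C)(C)C)[C@@H]1CC[C@@H](C)c2c1ccc(OC)c2OC | intermediate
17 | 7-lithio derivative of 16 (not isolated) | C[C@H](CO[Si](C)(C)C(C)(C)C)CCC[C@H](CO[Si](C)(C)C(C)(C)C)[C@@H]1CC[C@@H](C)c2c1cc([Li])c(OC)c2OC | intermediate
18 | (5R,8S)-8-[(2S,6S)-1,7-bis(tert-butyldimethylsilyloxy)-6-methylheptan-2-yl]-3,4-dimethoxy-5-methyl-5,6,7,8-tetrahydronaphthalene-2-carboxylic acid | C[C@H](CO[Si](C)(C)C(C)(C)C)CCC[C@H](CO[Si](C)(C)C(C)(C)C)[C@@H]1CC[C@@H](C)c2c1cc(C(=O)O)c(OC)c2OC | intermediate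
19 | (5R,8S)-8-[(2S,6S)-1,7-dihydroxy-6-methylheptan-2-yl]-3,4-dihydroxy-5-methyl-5,6,7,8-tetrahydronaphthalene-2-carboxylic acid | C[C@H](CO)CCC[C@H](CO)[C@@H]1CC[C@@H](C)c2c1cc(C(=O)O)c(O)c2O | target

**Count and risks**

Total steps: 11. Longest linear sequence: 10 steps (1 to 19 through steps 1–3 and 5–11).

Risk 1, step 9 (proposed new method). What may go wrong: addition of t-BuLi to boron before bromine–lithium exchange; bromination at the boron-bearing carbon, which would reopen the ring; or poor alignment of the migrating B–C bond with the ring π system in the seven-membered complex. The fallback uses known chemistry, sets out from 10 and comes back at 16. Zweifel olefination of 10 (vinylmagnesium bromide, THF; then I2, NaOMe, MeOH) should give (5S,6S,10S)-5-(2-bromo-3,4-dimethoxyphenyl)-11-(tert-butyldimethylsilyloxy)-6-[(tert-butyldimethylsilyloxy)methyl]-10-methylundec-1-ene F1. An intramolecular Heck reaction (Pd(OAc)2, P(o-tol)3, Ag2CO3, MeCN, 80 °C, 6-exo-trig) should close ring B to (1S)-1-[(2S,6S)-1,7-bis(tert-butyldimethylsilyloxy)-6-methylheptan-2-yl]-5,6-dimethoxy-4-methylidene-1,2,3,4-tetrahydronaphthalene F2. Acid-catalysed alkene isomerisation (p-TsOH cat., toluene, 60 °C) should move the double bond into the ring to give (1S)-1-[(2S,6S)-1,7-bis(tert-butyldimethylsilyloxy)-6-methylheptan-2-yl]-5,6-dimethoxy-4-methyl-1,2-dihydronaphthalene F3. Asymmetric hydrogenation of this trisubstituted alkene (H2, [Ir(cod)(L)]BArF with a chiral phosphine–oxazoline L, CH2Cl2), with the catalyst enantiomer that adds hydrogen to the face giving (4R), returns 16. In this fallback C-4 is set by catalyst control instead of by stereospecific transfer.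

Risk 2, step 5. What may go wrong: slow ionisation of the ortho-bromo carbinol, loss of diastereocontrol through epimerisation of the α-centre before reduction, or partial loss of the silyl ether under the acidic promoter. The fallback sets out from 4 and 6 and comes back at 8.
- Rhenium-catalysed 1,3-transposition of 6 (Re2O7 cat., Et2O) should give (E)-3-(2-bromo-3,4-dimethoxyphenyl)prop-2-en-1-ol F4.
- Pinnick oxidation of 4 (NaClO2, NaH2PO4, 2-methyl-2-butene, t-BuOH/H2O) should give (6S)-7-(tert-butyldimethylsilyloxy)-6-methylheptanoic acid F5.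
- Steglich esterification (DCC, DMAP, CH2Cl2) joins them as (E)-3-(2-bromo-3,4-dimethoxyphenyl)prop-2-en-1-yl (6S)-7-(tert-butyldimethylsilyloxy)-6-methylheptanoate F6.
- An enantioselective boron-enolate Ireland–Claisen rearrangement is run with a chiral 2-bromo-1,3-bis(arylsulfonyl)-4,5-diphenyl-1,3,2-diazaborolidine and a tertiary amine at −78 to −20 °C. The amine/solvent pair is chosen for the enolate geometry that leads through the chair transition state to the required diastereomer. It should give (2S,3S)-3-(2-bromo-3,4-dimethoxyphenyl)-2-[(4S)-5-(tert-butyldimethylsilyloxy)-4-methylpentyl]pent-4-enoic acid F7.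
- Reduction with LiAlH4 (Et2O, 0 °C) returns 8.

Risk 3, step 10. What may go wrong: incomplete or misdirected metalation (benzylic deprotonation or attack at silicon in place of ortho-lithiation), since a methoxy group is a weak director. The fallback sets out from 16 and comes back at 19. Global ether cleavage of 16 (BBr3, CH2Cl2, −78 to 0 °C; aqueous work-up) should give (5S,8R)-5-[(2S,6S)-1,7-dihydroxy-6-methylheptan-2-yl]-8-methyl-5,6,7,8-tetrahydronaphthalene-1,2-diol F8. Kolbe–Schmitt carboxylation of this catechol (KHCO3, CO2 under pressure, 150 °C) should place the carboxyl group at C-7, the only free position ortho to a phenolic oxygen, and return 19. This replaces lithiation by electrophilic carboxylation of the phenolate.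

Further compounds
F1 | step 9 | (5S,6S,10S)-5-(2-bromo-3,4-dimethoxyphenyl)-11-(tert-butyldimethylsilyloxy)-6-[(tert-butyldimethylsilyloxy)methyl]-10-methylundec-1-ene | C[C@H](CO[Si](C)(C)C(C)(C)C)CCC[C@H](CO[Si](C)(C)C(C)(C)C)[C@H](CCC=C)c1ccc(OC)c(OC)c1Br
F2 | step 9 | (1S)-1-[(2S,6S)-1,7-bis(tert-butyldimethylsilyloxy)-6-methylheptan-2-yl]-5,6-dimethoxy-4-methylidene-1,2,3,4-tetrahydronaphthalene | C[C@H](CO[Si](C)(C)C(C)(C)C)CCC[C@H](CO[Si](C)(C)C(C)(C)C)[C@@H]1CCC(=C)c2c1ccc(OC)c2OC
F3 | step 9 | (1S)-1-[(2S,6S)-1,7-bis(tert-butyldimethylsilyloxy)-6-methylheptan-2-yl]-5,6-dimethoxy-4-methyl-1,2-dihydronaphthalene | C[C@H](CO[Si](C)(C)C(C)(C)C)CCC[C@H](CO[Si](C)(C)C(C)(C)C)[C@@H]1CC=C(C)c2c1ccc(OC)c2OC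
F4 | step 5 | (E)-3-(2-bromo-3,4-dimethoxyphenyl)prop-2-en-1-ol | OC/C=C/c1ccc(OC)c(OC)c1Br
F5 | step 5 | (6S)-7-(tert-butyldimethylsilyloxy)-6-methylheptanoic acid | C[C@H](CO[Si](C)(C)C(C)(C)C)CCCCC(=O)O
F6 | step 5 | (E)-3-(2-bromo-3,4-dimethoxyphenyl)prop-2-en-1-yl (6S)-7-(tert-butyldimethylsilyloxy)-6-methylheptanoate | C[C@H](CO[Si](C)(C)C(C)(C)C)CCCCC(=O)OC/C=C/c1ccc(OC)c(OC)c1Br
F7 | step 5 | (2S,3S)-3-(2-bromo-3,4-dimethoxyphenyl)-2-[(4S)-5-(tert-butyldimethylsilyloxy)-4-methylpentyl]pent-4-enoic acid | C[C@H](CO[Si](C)(C)C(C)(C)C)CCC[C@H](C(=O)O)[C@H](C=C)c1ccc(OC)c(OC)c1Br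
F8 | step 10 | (5S,8R)-5-[(2S,6S)-1,7-dihydroxy-6-methylheptan-2-yl]-8-methyl-5,6,7,8-tetrahydronaphthalene-1,2-diol | C[C@H](CO)CCC[C@H](CO)[C@@H]1CC[C@@H](C)c2c1ccc(O)c2O
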